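## Structural features

The target consists of two fully substituted benzene rings joined by a single CH2 group. Ring A is an acylphloroglucinol: C1 carries the (R)-2-methylbutanoyl group, C2 and C6 carry hydroxyls chelated to the ketone, C3 a methyl, C4 a methoxy group and C5 the bridging methylene. Ring B is the arene of a 5,7-dihydroxy-6-methylchroman-4-one whose C8 holds the other end of the bridge. It is fused through C4a–C8a to ring C, a dihydropyranone made of O1, the quaternary gem-dimethyl C2, the methylene C3 and the C4 ketone. The only stereocentre is the alpha carbon of the side-chain ketone; it has no stereogenic neighbour, but it is enolisable and must be handled mildly. Other fragile features are the diarylmethane bridge between two phloroglucinol nuclei (fragmentation and exchange under acid or base), the chromanone ether (retro-oxa-Michael opening under strong base) and the air-sensitive polyphenols. The real difficulty is regiochemical: one of three oxygens of ring A must be methylated, and ring C must be annulated so that the ring methyl ends at C6 and not at C8, which a direct acid-mediated annulation of a methylphloroglucinol cannot guarantee. The key step uses the fact that C2 of ring C, bonded to O1 and two methyls, is the carbon of an aryl isopropyl ether, and that C3 lies beside the C4 carbonyl. C2–C3 can therefore be formed by insertion of a ketocarbenoid centred on C3 into the isopropyl methine C–H bond.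

## Logic of the disconnections

21 to 19 and 13. The bond between C8 of ring B and the bridging CH2 is cut. It is the only link between two independently accessible halves, and C8 is the single free, strongly nucleophilic ring carbon of 13. The gain is full convergence, with the stereocentre confined to the ring A half. The forward step requires that 19 release the reactive intermediate 20 under near-neutral conditions and that 13 capture it at carbon without exchange of the bridge.

19 to 18. The C5–CH2 bond of ring A is cut, since C5 is the only unsubstituted position of 18. This removes the one-carbon unit and its amine leaving group. The forward aminomethylation must stop at one substitution and avoid free formaldehyde, which would build symmetric dimers.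

18 to 17. The O–CH3 bond at C4 is cut. The hydroxyl para to the ketone is the most acidic and the least tied up in hydrogen bonding, so it can be told apart from the two ortho hydroxyls. The gain is a triol with no protecting groups. The demand is mono-alkylation with one equivalent of reagent.

17 to 14 and 15 through 16. The aryl–acyl bond at C1 of ring A is cut. The two free positions of 15 are equivalent, so a single regioisomer can form, and the stereocentre comes from the chiral pool. The demand is acylation without enolisation of 16 or of the product ketone.

13 to 12. The two O–acyl bonds are cut. The esters are protecting groups whose only task is to pass through the carbenoid step. Their removal must not open ring C irreversibly.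

12 to 11. The C2–C3 bond of ring C is cut. This reduces the bicyclic chromanone to a monocyclic arene with an isopropoxy group and a diazoketone side chain in ortho relationship. The forward step is the intramolecular carbenoid C–H insertion; it must beat ylide formation at the ether oxygen.

11 to 9 through 10. The C4–C3 bond (acyl carbon to diazomethyl carbon) is cut. The result is a benzoic acid. The doubly ortho-substituted acid chloride 10 must acylate diazomethane while the esters survive.

9 to 8 to 6 through 7. The oxidation level is adjusted and then the aryl–C4 bond is cut. Compound 6 has only two free positions, related by symmetry, each between the isopropoxy group and an ester oxygen. The carbonyl carbon can therefore only arrive beside the isopropoxy oxygen, which fixes the oxygen that becomes O1 before ring C exists. The demand is electrophilic formylation of a moderately activated, flanked position without loss of the isopropyl group.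

6 to 4 and 5. The O1–C2 bond (aryl oxygen to isopropyl carbon) is cut. The gain is a mirror-symmetric phenol. The etherification must be neutral so that acyl groups do not migrate between oxygens.

4 to 2 through 3. The aryl C–O bond at the position para to the ring methyl is cut. In 2 this is the only C–H bond without an ortho substituent, so a sterically governed C–H borylation followed by oxidation installs the oxygen directly. A longer entry by degrading the carboxyl group of a 3,5-dioxygenated 4-methylbenzoic acid was rejected. It needs four or five steps, ends in a Baeyer–Villiger-type oxidation of an aldehyde whose aryl group has no ortho or para donor and migrates poorly, and carries benzyl ethers that must later be exchanged for esters.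

2 to 1. The two O–acyl bonds are cut, leading to a cheap symmetric diphenol. The esters are introduced first because they tolerate every later step and are the groups needed in 11.

## Other disconnections considered

Alternative 1: Ring A is cut across C1–C2 and C5–C6. This gives the four-carbon silyl ketene acetal diene A1 (C2–C5, already carrying the C3 methyl, the C4 methoxy group and, on C5, the methylene bridge with the benzyl-protected chromanone) and the two-carbon dienophile A2, the (R)-ethoxy ynone. The forward key step would be a polar [4+2] union: the diene terminus C5 attacks the ynone beta carbon C6, C1 closes onto the acetal carbon C2, and the acetal methoxy group is expelled to aromatise, giving A3.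
- In its favour: the substitution pattern of ring A is fixed by construction. The C4 methoxy group is present from the start and the C2 and C6 oxygens are differentiated, so no selective O-methylation is needed; on this point it is better than the chosen plan (step 10). The bridge is carried as an ordinary C–C bond, so the late phloroglucinol–phloroglucinol coupling (step 12) and its exchange risk are avoided; this is also better.
- Against it: A1 is a labile, tetrasubstituted ketene acetal that can only be made from a chromanone already bearing a functionalised chain at C8, so the ring B and ring C regiochemistry still has to be solved elsewhere. A2 is a push–pull alkynyl ether of reduced dienophilicity, and its stereocentre sits beside an ynone carbonyl under Lewis-acidic or fluoride conditions. After the key step an ethyl ether ortho to the ketone and two benzyl ethers must still be removed.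
- Comparison: on structure it answers ring A but not ring C. On mechanism the regiochemistry of a polar cycloaddition is as predictable as that of the C–H insertion, but it is asked of far more elaborate partners. On step economy it is expected to be longer and more linear.

Alternative 2: Ring C is removed completely by cutting O1–C8a, C4a–C4 and O1–C2, leaving the ortho-silylaryl triflate A4 and 3-methylbut-2-enoic acid A6. In the forward key step fluoride would unmask aryne A5. The carboxylate oxygen would add to the aryne carbon remote from the flanking benzyloxy group (future C8a), the aryl anion at C4a would take over the acyl group from oxygen, and the resulting ortho-acyl phenoxide would close by oxa-Michael addition to give A7.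
- In its favour: ring C is built in one operation from a commodity acid. No diazo compound is handled, which is a clear advantage in operational safety. The benzyl ethers fall in one hydrogenolysis to give 13, from which the same end game applies. In step count for the ring closure itself it is better than the chosen plan.
- Against it: A4 is a pentasubstituted aryne precursor whose preparation (ortho-halogenation, silyl transfer, triflation) consumes the steps saved. The regiochemistry depends on an electronic bias of the unsymmetrical aryne and not on symmetry. Protonation of the aryl anion by the acid competes with acyl transfer and would stop at an aryl ester.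
- Comparison: on structure it addresses the same ring as the chosen plan. On mechanism both have one competing pathway (proton transfer there, ylide formation here), but the chosen plan fixes O1 rigorously before cyclisation. Overall step economy is judged about equal.

Alternative 3: Ring B is cut at C8–C8a, C5–C6, C7–C8 and C4a–C5. This leaves the pyranone-based diazoketone A8, which carries ring A through the future C8 benzylic carbon, and the siloxyalkyne A10. In the forward key step, irradiation would trigger a Wolff rearrangement to vinylketene A9. [2+2] addition of A10, four-electron ring opening, six-electron ring closure and tautomerisation would then give A11.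
- In its favour: the hexasubstituted ring B is delivered regiospecifically, with the ring methyl necessarily at C6. The bridge is in place before the arene exists, so no late methylene coupling is needed; on this point it is better than the chosen plan. The two ring B oxygens emerge differentiated, which is not needed here but is not a drawback.
- Against it: A8 requires diazo transfer to an elaborate beta-aryl ketone. A diazo carbon bearing a CH2 group can undergo 1,2-hydrogen shift in competition with the Wolff rearrangement. The aryl ketone of ring A and the pyranone enone absorb in the same region as the diazoketone, which puts the enolisable stereocentre at photochemical risk. Ring A must be carried as a bis-benzyl ether, and three protecting groups remain to be removed. The selective methylation of ring A is not avoided.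
- Comparison: on structure it solves the same C6 against C8 problem by building ring B, where the chosen plan builds ring C. On mechanism it needs four consecutive pericyclic events in a crowded system, against one bond formation on a simple arene. On step economy it is longer and less convergent.

Key step: step 7

Assumption: 14 is taken as commercially available in high enantiomeric purity, and the stereocentre is carried through and not created; rings B and C are numbered as in chroman-4-one and ring A from the acyl-bearing carbon as C1.

## Steps

Step 1
Reactants: 1 2-methylbenzene-1,3-diol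
Product: 2 2-methyl-1,3-phenylene bis(2,2-dimethylpropanoate)
Conditions: PivCl (2.5 equiv), Et3N, DMAP (cat.), CH2Cl2, 0 °C to rt
Reagents that add atoms: pivaloyl chloride, CC(C)(C)C(Cl)=O
Why: DMAP-catalysed O-acylation of both phenols (nucleophilic acyl substitution); the pivalates are installed first because they tolerate all steps up to the carbenoid reaction and are inert towards it.

Step 2
Reactants: 2 2-methyl-1,3-phenylene bis(2,2-dimethylpropanoate)
Product: 4 5-hydroxy-2-methyl-1,3-phenylene bis(2,2-dimethylpropanoate), via arylboronic ester 3 (not isolated)
Conditions: [Ir(OMe)(cod)]2 (1.5 mol %), dtbpy (3 mol %), B2pin2 (0.6 equiv), THF, 80 °C; then Oxone (2KHSO5·KHSO4·K2SO4), acetone/H2O, rt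
Reagents that add atoms: bis(pinacolato)diboron, CC1(C)OB(OC1(C)C)B1OC(C)(C)C(C)(C)O1 (boron and pinacolate of intermediate 3 only); potassium peroxymonosulfate from Oxone, [K+].[O-]S(=O)(=O)OO (phenol oxygen)
Why: Iridium-catalysed aromatic C–H borylation is sterically controlled, and C5 of 2 is the only ring C–H bond without an ortho substituent, so 3 should form as one regioisomer. Ipso-oxidation of the C–B bond by peroxymonosulfate (aryl shift from boron to oxygen) then gives the phenol under near-neutral conditions that leave aryl pivalates intact.

Step 3
Reactants: 4 5-hydroxy-2-methyl-1,3-phenylene bis(2,2-dimethylpropanoate); 5 propan-2-ol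
Product: 6 5-isopropoxy-2-methyl-1,3-phenylene bis(2,2-dimethylpropanoate)
Conditions: PPh3, DIAD, THF, 0 °C to rt
Reagents that add atoms: none
Why: Mitsunobu etherification of an acidic phenol with a secondary alcohol; the neutral conditions avoid phenoxide-mediated pivaloyl transfer, and no stereocentre is involved.

Step 4
Reactants: 6 5-isopropoxy-2-methyl-1,3-phenylene bis(2,2-dimethylpropanoate)
Product: 8 6-isopropoxy-3-methyl-2,4-bis(pivaloyloxy)benzaldehyde, via chloro ether 7 (not isolated)
Conditions: Cl2CHOMe, TiCl4, CH2Cl2, −78 to −20 °C; then ice/H2O
Reagents that add atoms: dichloromethyl methyl ether, COC(Cl)Cl (formyl carbon); water, O (carbonyl oxygen)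
Why: Rieche formylation, a Friedel–Crafts-type substitution by the chloro(methoxy)methyl cation. The two free positions of 6 are equivalent, each ortho to the isopropoxy donor and ortho or para to the acyloxy groups, so only one aldehyde can form and its carbonyl must lie beside the isopropoxy oxygen. Aqueous work-up hydrolyses chloro ether 7.

Step 5
Reactants: 8 6-isopropoxy-3-methyl-2,4-bis(pivaloyloxy)benzaldehyde
Product: 9 6-isopropoxy-3-methyl-2,4-bis(pivaloyloxy)benzoic acid
Conditions: NaClO2, NaH2PO4, 2-methylbut-2-ene, t-BuOH/H2O, rt
Reagents that add atoms: sodium chlorite, [Na+].[O-]Cl=O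
Why: Pinnick oxidation converts hindered aromatic aldehydes to acids under buffered, mildly acidic conditions; the alkene scavenges hypochlorous acid so the ring is not chlorinated, and esters and ether are untouched.

Step 6
Reactants: 9 6-isopropoxy-3-methyl-2,4-bis(pivaloyloxy)benzoic acid
Product: 11 2-diazo-1-[6-isopropoxy-3-methyl-2,4-bis(pivaloyloxy)phenyl]ethan-1-one, via acid chloride 10 (not isolated)
Conditions: (COCl)2, DMF (cat.), CH2Cl2, 0 °C to rt; evaporate; CH2N2 (3 equiv), Et2O, 0 °C to rt
Reagents that add atoms: diazomethane, C=[N+]=[N-]; oxalyl chloride, O=C(Cl)C(Cl)=O (chlorine of intermediate 10 only)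
Why: Acid chloride formation through the chloroiminium catalyst, then acylation of diazomethane as in the first stage of the Arndt–Eistert sequence; the excess diazomethane removes HCl so the diazoketone is not converted to a chloromethyl ketone.

Step 7
Reactants: 11 2-diazo-1-[6-isopropoxy-3-methyl-2,4-bis(pivaloyloxy)phenyl]ethan-1-one
Product: 12 2,2,6-trimethyl-4-oxochromane-5,7-diyl bis(2,2-dimethylpropanoate)
Conditions: Rh2(OAc)4 (1 mol %), CH2Cl2, reflux, slow addition of 11 at high dilution
Reagents that add atoms: none
Why: Rh2(OAc)4, a divalent-rhodium dimer, should expel N2 from 11 to give an electrophilic rhodium carbenoid at the future C3, which inserts into the methine C–H bond of the ortho isopropoxy group in a concerted, asynchronous three-centre process and so forms C2–C3. The closest known reaction type is the dirhodium-carboxylate-catalysed intramolecular C–H insertion of ortho-alkoxyaryl diazomethyl ketones to chroman-4-ones. Ring C closes in a six-membered mode (1,6-insertion through a six-membered transition state), because the atom that would give the usual five-membered ring is the ether oxygen, which bears no hydrogen, while the methyl C–H bonds are primary and would need a seven-membered ring. No stereocentre is formed, since C2 carries two identical methyl groups. The selectivity needed is insertion over oxonium-ylide formation at the ether oxygen followed by Stevens 1,2-shift to a benzofuranone. It should be secured by the weak, tertiary, oxygen-activated C–H bond, by the low nucleophilicity of an aryl ether oxygen conjugated to the ortho ketone and to a ring bearing two acyloxy groups, and by the moderately electrophilic acetate ligands. The pivalates offer only remote primary C–H bonds and carbonyl oxygens that could reach the carbenoid only through a seven-membered ring, and the fully substituted arene has no site within reach for aromatic cycloaddition. Slow addition keeps the diazo concentration low and suppresses carbene dimerisation. The position of ring C on ring B is not at stake here, because the single isopropoxy group was placed by symmetry in step 4.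

Step 8
Reactants: 12 2,2,6-trimethyl-4-oxochromane-5,7-diyl bis(2,2-dimethylpropanoate)
Product: 13 5,7-dihydroxy-2,2,6-trimethylchroman-4-one
Conditions: K2CO3 (3 equiv), MeOH (degassed), rt; then aq. HCl
Reagents that add atoms: none
Why: Base-mediated methanolysis of aryl esters, whose phenoxide leaving groups are stabilised by the peri and para ketone; any reversible retro-oxa-Michael opening of the 2,2-dimethylchromanone should reclose on neutralisation.

Step 9
Reactants: 14 (R)-2-methylbutanoic acid; 15 2-methylbenzene-1,3,5-triol
Product: 17 (R)-2-methyl-1-(2,4,6-trihydroxy-3-methylphenyl)butan-1-one, via (R)-2-methylbutanoyl chloride 16 (not isolated)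
Conditions: (COCl)2 (1.0 equiv), DMF (cat.), CH2Cl2, 0 °C to rt; then 15, AlCl3 (3.5 equiv), CH2Cl2/PhNO2, 0 °C to rt; aq. HCl
Reagents that add atoms: oxalyl chloride, O=C(Cl)C(Cl)=O (chlorine of intermediate 16 only)
Why: Friedel–Crafts acylation of the symmetric triol, whose two free positions are equivalent and which is deactivated against a second acylation, so one mono-ketone is expected. The stereocentre is taken unchanged from 14; the absence of amine base and the low temperature are meant to prevent ketene formation and enolisation.

Step 10
Reactants: 17 (R)-2-methyl-1-(2,4,6-trihydroxy-3-methylphenyl)butan-1-one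
Product: 18 (R)-1-(2,6-dihydroxy-4-methoxy-3-methylphenyl)-2-methylbutan-1-one
Conditions: Me2SO4 (1.0 equiv), K2CO3 (1.05 equiv), acetone, rt
Reagents that add atoms: dimethyl sulfate, COS(=O)(=O)OC
Why: Williamson O-methylation with one equivalent of reagent; the hydroxyl para to the ketone is the most acidic and the least hydrogen-bonded, so it should react first, and phenoxide formation lowers the acidity of the ketone alpha hydrogen and so protects the stereocentre.

Step 11
Reactants: 18 (R)-1-(2,6-dihydroxy-4-methoxy-3-methylphenyl)-2-methylbutan-1-one
Product: 19 (R)-1-{3-[(dimethylamino)methyl]-2,6-dihydroxy-4-methoxy-5-methylphenyl}-2-methylbutan-1-one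
Conditions: Me2NCH2NMe2 (1.1 equiv), 1,4-dioxane, rt
Reagents that add atoms: bis(dimethylamino)methane, CN(C)CN(C)C
Why: Mannich aminomethylation by the iminium ion released from the aminal, at C5, the only unsubstituted ring carbon of 18; the preformed aminal avoids free formaldehyde and hence methylene-bridged homodimers.

Step 12
Reactants: 19 (R)-1-{3-[(dimethylamino)methyl]-2,6-dihydroxy-4-methoxy-5-methylphenyl}-2-methylbutan-1-one; 13 5,7-dihydroxy-2,2,6-trimethylchroman-4-one
Product: 21 8-({2,4-dihydroxy-6-methoxy-5-methyl-3-[(2R)-2-methylbutanoyl]phenyl}methyl)-5,7-dihydroxy-2,2,6-trimethylchroman-4-one, via o-quinone methide 20 (not isolated)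
Conditions: 13 (1.2 equiv), 1,4-dioxane, 90 °C, N2
Reagents that add atoms: none
Why: Thermal loss of dimethylamine from the ortho-hydroxybenzylamine gives o-quinone methide 20, which is captured in a Michael-type Friedel–Crafts alkylation by C8 of 13, its only free ring carbon (ortho to the 7-hydroxyl, para to the 5-hydroxyl). Re-aromatisation drives C-alkylation while O-alkylation is reversible; no stereocentre is formed, and the near-neutral medium should leave the alpha stereocentre untouched.

## Compound list

1 | 2-methylbenzene-1,3-diol | Cc1c(O)cccc1O | starting material
2 | 2-methyl-1,3-phenylene bis(2,2-dimethylpropanoate) | Cc1c(OC(=O)C(C)(C)C)cccc1OC(=O)C(C)(C)C | intermediate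
3 | 2-methyl-5-(4,4,5,5-tetramethyl-1,3,2-dioxaborolan-2-yl)-1,3-phenylene bis(2,2-dimethylpropanoate) | Cc1c(OC(=O)C(C)(C)C)cc(B2OC(C)(C)C(C)(C)O2)cc1OC(=O)C(C)(C)C | intermediate
4 | 5-hydroxy-2-methyl-1,3-phenylene bis(2,2-dimethylpropanoate) | Cc1c(OC(=O)C(C)(C)C)cc(O)cc1OC(=O)C(C)(C)C | intermediate
5 | propan-2-ol | CC(C)O | starting material
6 | 5-isopropoxy-2-methyl-1,3-phenylene bis(2,2-dimethylpropanoate) | CC(C)Oc1cc(OC(=O)C(C)(C)C)c(C)c(OC(=O)C(C)(C)C)c1 | intermediate
7 | 4-[chloro(methoxy)methyl]-5-isopropoxy-2-methyl-1,3-phenylene bis(2,2-dimethylpropanoate) | CC(C)Oc1cc(OC(=O)C(C)(C)C)c(C)c(OC(=O)C(C)(C)C)c1C(Cl)OC | intermediate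
8 | 6-isopropoxy-3-methyl-2,4-bis(pivaloyloxy)benzaldehyde | CC(C)Oc1cc(OC(=O)C(C)(C)C)c(C)c(OC(=O)C(C)(C)C)c1C=O | intermediate
9 | 6-isopropoxy-3-methyl-2,4-bis(pivaloyloxy)benzoic acid | CC(C)Oc1cc(OC(=O)C(C)(C)C)c(C)c(OC(=O)C(C)(C)C)c1C(=O)O | intermediate
10 | 6-isopropoxy-3-methyl-2,4-bis(pivaloyloxy)benzoyl chloride | CC(C)Oc1cc(OC(=O)C(C)(C)C)c(C)c(OC(=O)C(C)(C)C)c1C(=O)Cl | intermediate
11 | 2-diazo-1-[6-isopropoxy-3-methyl-2,4-bis(pivaloyloxy)phenyl]ethan-1-one | CC(C)Oc1cc(OC(=O)C(C)(C)C)c(C)c(OC(=O)C(C)(C)C)c1C(=O)C=[N+]=[N-] | intermediate
12 | 2,2,6-trimethyl-4-oxochromane-5,7-diyl bis(2,2-dimethylpropanoate) (5,7-bis(pivaloyloxy)-2,2,6-trimethylchroman-4-one) | CC(C)(C)C(=O)Oc1cc2OC(C)(C)CC(=O)c2c(OC(=O)C(C)(C)C)c1C | intermediate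
13 | 5,7-dihydroxy-2,2,6-trimethylchroman-4-one | Cc1c(O)cc2OC(C)(C)CC(=O)c2c1O | intermediate
14 | (R)-2-methylbutanoic acid | CC[C@@H](C)C(=O)O | starting material
15 | 2-methylbenzene-1,3,5-triol | Cc1c(O)cc(O)cc1O | starting material
16 | (R)-2-methylbutanoyl chloride | CC[C@@H](C)C(=O)Cl | intermediate
17 | (R)-2-methyl-1-(2,4,6-trihydroxy-3-methylphenyl)butan-1-one | CC[C@@H](C)C(=O)c1c(O)cc(O)c(C)c1O | intermediate
18 | (R)-1-(2,6-dihydroxy-4-methoxy-3-methylphenyl)-2-methylbutan-1-one | CC[C@@H](C)C(=O)c1c(O)cc(OC)c(C)c1O | intermediate
19 | (R)-1-{3-[(dimethylamino)methyl]-2,6-dihydroxy-4-methoxy-5-methylphenyl}-2-methylbutan-1-one | CC[C@@H](C)C(=O)c1c(O)c(C)c(OC)c(CN(C)C)c1O | intermediate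
20 | (R)-3-hydroxy-5-methoxy-4-methyl-2-(2-methylbutanoyl)-6-methylidenecyclohexa-2,4-dien-1-one | CC[C@@H](C)C(=O)C1=C(O)C(C)=C(OC)C(=C)C1=O | intermediate
21 | 8-({2,4-dihydroxy-6-methoxy-5-methyl-3-[(2R)-2-methylbutanoyl]phenyl}methyl)-5,7-dihydroxy-2,2,6-trimethylchroman-4-one | CC[C@@H](C)C(=O)c1c(O)c(C)c(OC)c(Cc2c(O)c(C)c(O)c3c2OC(C)(C)CC3=O)c1O | target

## Step count and least certain steps

Total step count: 12. Longest linear sequence: 9 steps (steps 1 to 8 and step 12, from 1). The ring A branch (steps 9 to 11) converges in step 12.

Step 7 (key step). The most likely failure is capture of the carbenoid by the lone pair of the ether oxygen, giving an oxonium ylide that undergoes 1,2-shift of the isopropyl group to a five-membered benzofuranone; loss of the carbenoid by dimerisation is the second risk. Both compete because the ether oxygen lies closer to the carbenoid than the methine hydrogen. The fallback gives up the insertion and sets out from the symmetric phenol 4. Acylation with 3-methylbut-2-enoyl chloride and Et3N should give the aryl ester 5-[(3-methylbut-2-enoyl)oxy]-2-methyl-1,3-phenylene bis(2,2-dimethylpropanoate) F1. Fries rearrangement (MeSO3H or BF3·OEt2, 60 °C) can only deliver the acyl group to one of the two equivalent ortho positions, giving 1-[6-hydroxy-3-methyl-2,4-bis(pivaloyloxy)phenyl]-3-methylbut-2-en-1-one F2. F2 should close under the same conditions by oxa-Michael addition and rejoin the route at 12. Partial loss of pivalate under the acid would be harmless, since step 8 removes both.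

Step 4. The likely failures are sluggish substitution at a doubly flanked position of an only moderately activated ring, made worse by coordination of TiCl4 to the ester carbonyls, and Lewis-acid dealkylation of the isopropyl ether once it stands ortho to the new carbonyl. The fallback sets out from 4 and reverses the order of events. Magnesium-phenoxide-directed ortho-formylation (MgCl2, Et3N, paraformaldehyde, MeCN, reflux) should give 6-hydroxy-3-methyl-2,4-bis(pivaloyloxy)benzaldehyde F3, again at the only kind of free position. O-alkylation of F3 with 2-bromopropane and K2CO3 in DMF then rejoins the route at 8.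

Step 9. The likely failure is partial racemisation, through enolisation of the aluminium-bound acyl species derived from 16 or of the chelated product ketone, together with some O-acylation or double acylation. The fallback sets out from 14 and replaces the electrophilic acylation by an organolithium addition. Acid chloride 16 and N,O-dimethylhydroxylamine should give (R)-N-methoxy-N,2-dimethylbutanamide F4. Triol 15 is protected as 1,3,5-tris(methoxymethoxy)-2-methylbenzene F5, which is lithiated with n-BuLi at one of its two equivalent ring positions and added to F4 at −78 °C. This should give (R)-2-methyl-1-[2,4,6-tris(methoxymethoxy)-3-methylphenyl]butan-1-one F6. Mild acid methanolysis (HCl, MeOH, rt) then rejoins the route at 17.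

Step 10. The likely failure is over-alkylation or alkylation at whichever ortho hydroxyl is not hydrogen-bonded at the moment, giving the isomeric monomethyl ether or a dimethyl ether. The fallback sets out from 17 and replaces selective alkylation by selective dealkylation. Exhaustive methylation (excess Me2SO4, K2CO3, acetone, reflux) should give (R)-2-methyl-1-(2,4,6-trimethoxy-3-methylphenyl)butan-1-one F7. Chelation-controlled ortho-demethylation with excess BCl3 (CH2Cl2, −78 °C to rt) should then cleave only the two methoxy groups flanking the ketone and rejoin the route at 18.

Step 12. The likely failures are exchange of the bridge (fragmentation of the benzylic C–C or C–N bond and recombination to symmetric dimers), O-alkylation that fails to revert, and slow epimerisation of the alpha stereocentre on prolonged heating with amine. The fallback reverses the roles of the two halves and sets out from 13. Aminomethylation at C8 with Me2NCH2NMe2 should give 8-[(dimethylamino)methyl]-5,7-dihydroxy-2,2,6-trimethylchroman-4-one F8. On heating with 18 in 1,4-dioxane, F8 should release the ring B quinone methide, which is captured at C5 of 18, and the route is rejoined at 21.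

## Further compounds

F1 | step 7 | 5-[(3-methylbut-2-enoyl)oxy]-2-methyl-1,3-phenylene bis(2,2-dimethylpropanoate) | CC(C)=CC(=O)Oc1cc(OC(=O)C(C)(C)C)c(C)c(OC(=O)C(C)(C)C)c1
F2 | step 7 | 1-[6-hydroxy-3-methyl-2,4-bis(pivaloyloxy)phenyl]-3-methylbut-2-en-1-one | CC(C)=CC(=O)c1c(O)cc(OC(=O)C(C)(C)C)c(C)c1OC(=O)C(C)(C)C
F3 | step 4 | 6-hydroxy-3-methyl-2,4-bis(pivaloyloxy)benzaldehyde | Cc1c(OC(=O)C(C)(C)C)cc(O)c(C=O)c1OC(=O)C(C)(C)C
F4 | step 9 | (R)-N-methoxy-N,2-dimethylbutanamide | CC[C@@H](C)C(=O)N(C)OC
F5 | step 9 | 1,3,5-tris(methoxymethoxy)-2-methylbenzene | Cc1c(OCOC)cc(OCOC)cc1OCOC
F6 | step 9 | (R)-2-methyl-1-[2,4,6-tris(methoxymethoxy)-3-methylphenyl]butan-1-one | CC[C@@H](C)C(=O)c1c(OCOC)cc(OCOC)c(C)c1OCOC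
F7 | step 10 | (R)-2-methyl-1-(2,4,6-trimethoxy-3-methylphenyl)butan-1-one | CC[C@@H](C)C(=O)c1c(OC)cc(OC)c(C)c1OC
F8 | step 12 | 8-[(dimethylamino)methyl]-5,7-dihydroxy-2,2,6-trimethylchroman-4-one | CN(C)Cc1c(O)c(C)c(O)c2C(=O)CC(C)(C)Oc12
A1 | alternative 1 | 5,7-bis(benzyloxy)-8-[3,5-dimethoxy-4-methyl-5-(trimethylsilyloxy)penta-2,4-dien-1-yl]-2,2,6-trimethylchroman-4-one | COC(O[Si](C)(C)C)=C(C)C(OC)=CCc1c(OCc2ccccc2)c(C)c(OCc2ccccc2)c2C(=O)CC(C)(C)Oc12
A2 | alternative 1 | (R)-1-ethoxy-4-methylhex-1-yn-3-one | CCOC#CC(=O)[C@H](C)CC
A3 | alternative 1 | (R)-5,7-bis(benzyloxy)-8-{[2-ethoxy-4-hydroxy-6-methoxy-5-methyl-3-(2-methylbutanoyl)phenyl]methyl}-2,2,6-trimethylchroman-4-one | CC[C@@H](C)C(=O)c1c(O)c(C)c(OC)c(Cc2c(OCc4ccccc4)c(C)c(OCc5ccccc5)c3c2OC(C)(C)CC3=O)c1OCC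
A4 | alternative 2 | 3,5-bis(benzyloxy)-4-methyl-2-(trimethylsilyl)phenyl trifluoromethanesulfonate | Cc1c(OCc2ccccc2)cc(OS(=O)(=O)C(F)(F)F)c([Si](C)(C)C)c1OCc1ccccc1
A5 | alternative 2 | 3,5-bis(benzyloxy)-4-methyl-1,2-didehydrobenzene | CC1=C(OCc2ccccc2)C#CC=C1OCc1ccccc1
A6 | alternative 2 | 3-methylbut-2-enoic acid | CC(C)=CC(=O)O
A7 | alternative 2 | 5,7-bis(benzyloxy)-2,2,6-trimethylchroman-4-one | Cc1c(OCc2ccccc2)cc2OC(C)(C)CC(=O)c2c1OCc1ccccc1
A8 | alternative 3 | (R)-6-{3-[2,4-bis(benzyloxy)-6-methoxy-5-methyl-3-(2-methylbutanoyl)phenyl]-2-diazopropanoyl}-2,2-dimethyl-2,3-dihydro-4H-pyran-4-one | CC1(C)CC(=O)C=C(O1)C(=O)C(=[N+]=[N-])Cc1c(OC)c(C)c(OCc2ccccc2)c(C(=O)[C@H](C)CC)c1OCc1ccccc1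
A9 | alternative 3 | (R)-3-[2,4-bis(benzyloxy)-6-methoxy-5-methyl-3-(2-methylbutanoyl)phenyl]-2-(6,6-dimethyl-4-oxo-5,6-dihydro-4H-pyran-2-yl)prop-1-en-1-one | CC1(C)CC(=O)C=C(O1)C(=C=O)Cc1c(OC)c(C)c(OCc2ccccc2)c(C(=O)[C@H](C)CC)c1OCc1ccccc1
A10 | alternative 3 | triisopropyl(prop-1-yn-1-yloxy)silane | CC#CO[Si](C(C)C)(C(C)C)C(C)C
A11 | alternative 3 | (R)-8-{[2,4-bis(benzyloxy)-6-methoxy-5-methyl-3-(2-methylbutanoyl)phenyl]methyl}-5-hydroxy-2,2,6-trimethyl-7-[(triisopropylsilyl)oxy]chroman-4-one | CC1(C)CC(=O)c2c(O)c(C)c(O[Si](C(C)C)(C(C)C)C(C)C)c(Cc3c(OC)c(C)c(OCc4ccccc4)c(C(=O)[C@H](C)CC)c3OCc3ccccc3)c2O1
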